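Which flask ends with more monomer in chains, dusk or summer?

- the winner by amount of monomer in chains, in percent of the solid monomer charged; "neither" if no more than 2 percentage points parts them (dusk / summer / neither)
- how much monomer in chains is there at the end, in percent of the solid monomer charged: dusk
- how much monomer in chains is there at the end, in percent of the solid monomer charged: summer

| flask | solid monomer | initiator | remark | time |
|---|---|---|---|---|
| red | 1.7 M | 75 mM | run made earlier |  |
| dusk | 1.5 M | 75 mM |  | 3.0 d |
| summer | 1.0 M | 250 mM |  | 0.80 d |

red run (percent of the solid monomer charged)

| time / h | monomer in chains / % | solid monomer / % |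
|---|---|---|
| 2.00 | 1.1 | 96.7 |
| 4.00 | 4.1 | 91.1 |
| 6.00 | 5.5 | 89.1 |
| 8.00 | 8.1 | 81.4 |
| 10.0 | 7.4 | 76.8 |
| 12.0 | 9.6 | 74.7 |
| 15.0 | 12.2 | 69.5 |

(each reading ± 1 percentage point)

- given per volume of solution although it is solid: solid monomer
- the earlier runs were read with a standard deviation of 1 percentage point
- reactions considered so far: free monomer + growing radical -> monomer in chains + growing radical; initiator -> 2 initiating radical; solid monomer <-> free monomer; free monomer + initiating radical -> growing radical + monomer in chains; 2 growing radical -> dead chain
- at the start none of the solid monomer is in solution
- no earlier run changes the charge of initiator; that part of a forecast is a guess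

Monomer must leave the solid before it can enter a chain, so start with the solid. In the red run the solid monomer fell to 69.5% by 15.0 h. Multiplying the loss by the charge and dividing by the time gives 0.0346 M/h, the mean dissolving flux. I assume that this flux doesn't depend on the charge. Replacing the curve by this mean has a cost: the red readings give more early than late, 0.0395 M/h up to 8.00 h and 0.0289 M/h afterwards.

Now take two extreme flasks. In the first, dissolving is the rate-limiting step, and each dissolved monomer enters a chain at once. Summer then reaches 66.4% of its charge, while for dusk this flux reckons 1.81 d for the whole charge, less than its 3.0 d. In the second, chains keep the share of dissolved monomer read in red at 15.0 h, 0.400. That gives summer 26.5% and dusk 40.0%.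

Dusk has red's initiator, and red's share read 0.435 early and 0.345 late, so I put dusk somewhat below 40.0%. Summer has 3.33 times red's initiator. Growing radicals die in pairs, so I scale the share by the square root, 1.83. This is a guess, since no run varies the initiator, and it puts summer near 48.5%, between its extremes.

The forecast, holding that “the radical supply is fading”, chose summer, with 18% for dusk and 28% for summer.

Dusk gives 34.6% and summer 52.2%, so summer wins.

    free monomer + growing radical → monomer in chains + growing radical, rate k1*[growing radical]*[free monomer] (k = 107 /M/s)
    initiator → 2 initiating radical (k = 3.28 × 10⁻⁵ /s)
    solid monomer ⇌ free monomer, rate k3*(cs3 - [free monomer]) while solid is left; crystals form when [free monomer] > cs3 (solubility = 1.10 M, k = 1.02 × 10⁻⁵ /s)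
    free monomer + initiating radical → growing radical + monomer in chains (k = 1120 /M/s)
    2 growing radical → dead chain (k = 6.00 × 10⁷ /M/s)

In summer, 27.0% of the charge is still solid at 0.800 d, so 73.0% has dissolved, against the 66.4% reckoned. Its mean flux is 0.0380 M/h, against 0.0346 M/h from red.

Take a neighbour of summer charged with 1.7 M of solid monomer. The flux gives 39.1% dissolved in 0.80 d. The neighbour itself has 42.9% dissolved and 30.7% in chains, which is 0.522 M against summer's 0.522 M.

(Readings and results are simulated on assumed constants.)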